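**Retrosynthetic overview** (labdane numbering: C3 carries the angelate, C4 the CH3/CH2OH pair, C8 the exocyclic methylene)

1. Target ⇒ bicyclic 3‑hydroxy‑18‑silyloxy 2‑(trimethylsilyl)ethyl ester, by angelate C–O formation and removal of two silicon groups.
2. Bicycle ⇒ acyclic all‑E tetraene carbinol, by one radical cycloisomerisation. H‑atom transfer to the 2‑(silyloxymethyl)allyl terminus gives the C4 radical; C4–C5 closes ring A first, C10–C9 closes ring B second, and loss of H from the C8 methyl gives the exocyclic alkene. The single carbinol centre (C3) controls C4, C5, C9 and C10.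
3. Tetraene ⇒ C14 trienyl aldehyde + 2‑bromoallyl silyl ether (enantioselective Ni/Cr alkenylation sets C3).
4. Trienyl aldehyde ⇒ two rounds of isopropenyl Grignard addition / vinyl ether Claisen rearrangement from a C6 enoate aldehyde; each round installs one E‑trisubstituted alkene.
5. C6 aldehyde ⇒ but‑2‑ynoate ester + 3‑oxopropyl organocopper (syn‑carbocupration fixes the 13E enoate).

**Assumption:** the given SMILES is read as the (1R,4aS,5S,6R,8aS)‑decalin, an ent‑labdane with equatorial 3‑angeloyloxy and equatorial 4‑hydroxymethyl groups. Carbinols 9 and 13 are carried as racemates because that centre is destroyed in the next step.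

---

**Step 1**
Reactants: 1 but‑2‑ynoic acid
Product: 2 2‑(trimethylsilyl)ethyl but‑2‑ynoate
Conditions: 2‑(trimethylsilyl)ethanol, DCC, DMAP (cat.), CH2Cl2, 0 °C to rt
Reagents that add atoms: 2‑(trimethylsilyl)ethanol, OCC[Si](C)(C)C
Why: Steglich esterification of an unhindered acid with a primary alcohol; carbodiimide activation at 0 °C with only catalytic DMAP avoids conjugate addition to the ynoate, and no stereocentre is formed.

**Step 2**
Reactants: 2 2‑(trimethylsilyl)ethyl but‑2‑ynoate; 3 2‑(2‑bromoethyl)‑1,3‑dioxolane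
Product: 7 2‑(trimethylsilyl)ethyl (2E)‑3‑methyl‑6‑oxohex‑2‑enoate, via Grignard reagent 4 (not isolated), via organocopper reagent 5 (not isolated), via dioxolane enoate 6 (not isolated)
Conditions: 3, Mg, THF, 25 °C; CuBr·SMe2 (1 equiv), −40 °C; 2, −78 °C, 2 h, MeOH quench at −78 °C; then 2 M aq. HCl, THF, rt
Reagents that add atoms: water, O
Why: Normant‑type syn‑carbocupration of the ynoate places the new alkyl group and the vinylic copper cis, so cold protonation gives the E‑enoate (chain trans to the ester), and the dioxolane is then hydrolysed by dilute acid in the same flask; no stereocentre is formed.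

**Step 3**
Reactants: 7 2‑(trimethylsilyl)ethyl (2E)‑3‑methyl‑6‑oxohex‑2‑enoate; 8 isopropenylmagnesium bromide
Product: 9 2‑(trimethylsilyl)ethyl (2E)‑6‑hydroxy‑3,7‑dimethylocta‑2,7‑dienoate (racemic at C6)
Conditions: 8 (1.1 equiv), THF, −78 °C; aq. NH4Cl
Reagents that add atoms: none
Why: Grignard 1,2‑addition at −78 °C is chemoselective for the aldehyde over the β,β‑disubstituted enoate ester; the carbinol centre is left racemic because step 4 erases it.

**Step 4**
Reactants: 9 2‑(trimethylsilyl)ethyl (2E)‑6‑hydroxy‑3,7‑dimethylocta‑2,7‑dienoate; 10 ethoxyethene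
Product: 12 2‑(trimethylsilyl)ethyl (2E,6E)‑3,7‑dimethyl‑10‑oxodeca‑2,6‑dienoate, via allyl vinyl ether 11 (not isolated)
Conditions: 10 (as solvent), Hg(OAc)2 (0.3 equiv), reflux, 24 h; K2CO3, evaporate; toluene, 120 °C, sealed tube
Reagents that add atoms: none
Why: Hg(OAc)2‑catalysed transvinylation followed by Claisen [3,3] rearrangement through a chair with the chain equatorial (the 2‑methyl group penalises the axial alternative) gives the E‑trisubstituted alkene and the two‑carbon‑homologated aldehyde directly; the carbinol centre is erased.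

**Step 5**
Reactants: 12 2‑(trimethylsilyl)ethyl (2E,6E)‑3,7‑dimethyl‑10‑oxodeca‑2,6‑dienoate; 8 isopropenylmagnesium bromide
Product: 13 2‑(trimethylsilyl)ethyl (2E,6E)‑10‑hydroxy‑3,7,11‑trimethyldodeca‑2,6,11‑trienoate (racemic at C10)
Conditions: 8 (1.1 equiv), THF, −78 °C; aq. NH4Cl
Reagents that add atoms: none
Why: same chemoselective Grignard 1,2‑addition as step 3; the racemic centre is erased in step 6.

**Step 6**
Reactants: 13 2‑(trimethylsilyl)ethyl (2E,6E)‑10‑hydroxy‑3,7,11‑trimethyldodeca‑2,6,11‑trienoate; 10 ethoxyethene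
Product: 15 2‑(trimethylsilyl)ethyl (2E,6E,10E)‑3,7,11‑trimethyl‑14‑oxotetradeca‑2,6,10‑trienoate, via allyl vinyl ether 14 (not isolated)
Conditions: 10 (as solvent), Hg(OAc)2 (0.3 equiv), reflux, 24 h; K2CO3, evaporate; toluene, 120 °C, sealed tube
Reagents that add atoms: none
Why: second transvinylation/Claisen rearrangement, with the same chair‑controlled E selectivity as step 4; no stereocentre remains.

**Step 7**
Reactants: 16 2‑bromoprop‑2‑en‑1‑ol
Product: 17 tert‑butyl[(2‑bromoprop‑2‑en‑1‑yl)oxy]dimethylsilane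
Conditions: TBSCl, imidazole, CH2Cl2, 0 °C to rt
Reagents that add atoms: tert‑butyldimethylsilyl chloride, CC(C)(C)[Si](C)(C)Cl
Why: routine silylation of a primary alcohol; the bulky silyl ether later differentiates the two hydroxyls and biases C4.

**Step 8**
Reactants: 15 2‑(trimethylsilyl)ethyl (2E,6E,10E)‑3,7,11‑trimethyl‑14‑oxotetradeca‑2,6,10‑trienoate; 17 tert‑butyl[(2‑bromoprop‑2‑en‑1‑yl)oxy]dimethylsilane
Product: 19 2‑(trimethylsilyl)ethyl (2E,6E,10E,14R)‑15‑({[tert‑butyl(dimethyl)silyl]oxy}methyl)‑14‑hydroxy‑3,7,11‑trimethylhexadeca‑2,6,10,15‑tetraenoate, via trimethylsilyl ether 18 (not isolated)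
Conditions: CrCl2 (10 mol%), chiral 4‑isopropyloxazoline–aryl methanesulfonamide ligand (Kishi type, 11 mol%, antipode chosen for Si‑face addition), 1,8‑bis(dimethylamino)naphthalene (11 mol%), NiCl2(2,9‑dimethyl‑1,10‑phenanthroline) (2 mol%), Mn (2 equiv), LiCl, TMSCl (2 equiv), 17 (1.5 equiv), MeCN, rt; then 1 M aq. HCl, THF, 0 °C
Reagents that add atoms: none
Why: catalytic asymmetric Nozaki–Hiyama–Kishi alkenylation; the alkenylchromium adds only to the aldehyde (the enoate ester is untouched) and the chiral chromium complex directs Si‑face attack to set the 14R carbinol (future C3), the silyl‑trapped product being hydrolysed on work‑up.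

**Step 9** (key step)
Reactants: 19 2‑(trimethylsilyl)ethyl (2E,6E,10E,14R)‑15‑({[tert‑butyl(dimethyl)silyl]oxy}methyl)‑14‑hydroxy‑3,7,11‑trimethylhexadeca‑2,6,10,15‑tetraenoate
Product: 20 2‑(trimethylsilyl)ethyl (2E)‑5‑[(1R,4aS,5S,6R,8aS)‑5‑({[tert‑butyl(dimethyl)silyl]oxy}methyl)‑6‑hydroxy‑5,8a‑dimethyl‑2‑methylidenedecahydronaphthalen‑1‑yl]‑3‑methylpent‑2‑enoate
Conditions: Co(salen)Cl (5 mol%; salen = (R,R)‑N,N'‑bis(3,5‑di‑tert‑butylsalicylidene)cyclohexane‑1,2‑diaminate; trivalent cobalt), PhSiH3 (10 mol%), degassed benzene, 0.01 M, 22 °C, stopped before full conversion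
Reagents that add atoms: none
Why: Proposed new method: the cobalt hydride formed from Co(salen)Cl and PhSiH3 transfers H• in Markovnikov fashion only to the 1,1‑disubstituted alkene (trisubstituted alkenes and the enoate react far more slowly), giving the tertiary C4 radical next to the carbinol; allylic 1,3‑strain holds the C3–H in the radical plane, so the C5=C10 alkene is attacked 6‑endo through a chair with the hydroxyl equatorial and the bulkier CH2OTBS group equatorial (methyl axial), the C10 radical then closes ring B 6‑endo on the E C8=C9 alkene through a second chair (trans‑decalin, side chain equatorial), and divalent cobalt abstracts the least hindered hydrogen (C17 methyl) from the tertiary C8 radical to give the exocyclic alkene and regenerate the hydride, so the one 14R centre sets C4, C5, C9 and C10 and the reaction is a pure isomerisation; the closest known reaction types are Co(salen)Cl/PhSiH3 hydrogen‑atom‑transfer cycloisomerisation of dienes, hydrogen‑atom‑transfer‑initiated radical bicyclisation of hydroxylated polyenes (terminated on arenes) and cobalt catalytic chain transfer, which removes a methyl hydrogen next to a tertiary radical.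

**Step 10**
Reactants: 20 2‑(trimethylsilyl)ethyl (2E)‑5‑[(1R,4aS,5S,6R,8aS)‑5‑({[tert‑butyl(dimethyl)silyl]oxy}methyl)‑6‑hydroxy‑5,8a‑dimethyl‑2‑methylidenedecahydronaphthalen‑1‑yl]‑3‑methylpent‑2‑enoate; 21 angelic acid ((2Z)‑2‑methylbut‑2‑enoic acid)
Product: 23 2‑(trimethylsilyl)ethyl (2E)‑5‑[(1R,4aS,5S,6R,8aS)‑5‑({[tert‑butyl(dimethyl)silyl]oxy}methyl)‑5,8a‑dimethyl‑2‑methylidene‑6‑{[(2Z)‑2‑methylbut‑2‑enoyl]oxy}decahydronaphthalen‑1‑yl]‑3‑methylpent‑2‑enoate, via mixed anhydride 22 (not isolated)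
Conditions: 21, 2,4,6‑trichlorobenzoyl chloride, Et3N, toluene, rt, 2 h; then 20, toluene, 80 °C (no DMAP)
Reagents that add atoms: none
Why: Yamaguchi‑type mixed‑anhydride esterification; the hindered equatorial alcohol attacks the less shielded angeloyl carbonyl, and leaving out nucleophilic catalysts prevents addition–elimination isomerisation of the Z (angelate) to the E (tiglate) ester; no stereocentre is touched.

**Step 11**
Reactants: 23 2‑(trimethylsilyl)ethyl (2E)‑5‑[(1R,4aS,5S,6R,8aS)‑5‑({[tert‑butyl(dimethyl)silyl]oxy}methyl)‑5,8a‑dimethyl‑2‑methylidene‑6‑{[(2Z)‑2‑methylbut‑2‑enoyl]oxy}decahydronaphthalen‑1‑yl]‑3‑methylpent‑2‑enoate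
Product: 24 (2E)‑5‑[(1R,4aS,5S,6R,8aS)‑5‑(hydroxymethyl)‑5,8a‑dimethyl‑2‑methylidene‑6‑{[(2Z)‑2‑methylbut‑2‑enoyl]oxy}decahydronaphthalen‑1‑yl]‑3‑methylpent‑2‑enoic acid (CNP0420226.2)
Conditions: TBAF, AcOH (1:1, excess), THF, 0 °C to rt
Reagents that add atoms: none
Why: fluoride‑induced desilylation cleaves the primary silyl ether and fragments the 2‑(trimethylsilyl)ethyl ester (to ethene and Me3SiF) in one operation, while the AcOH buffer keeps the freed C18 hydroxyl protonated so the angelate neither migrates to it nor isomerises; no stereocentre is touched.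

---

**Compound list**

1 | but‑2‑ynoic acid | CC#CC(=O)O | starting material
2 | 2‑(trimethylsilyl)ethyl but‑2‑ynoate | CC#CC(=O)OCC[Si](C)(C)C | intermediate
3 | 2‑(2‑bromoethyl)‑1,3‑dioxolane | BrCCC1OCCO1 | starting material
4 | [2‑(1,3‑dioxolan‑2‑yl)ethyl]magnesium bromide | Br[Mg]CCC1OCCO1 | intermediate
5 | [2‑(1,3‑dioxolan‑2‑yl)ethyl]copper (monovalent copper, MgBr2 complex) | [Cu]CCC1OCCO1 | intermediate
6 | 2‑(trimethylsilyl)ethyl (2E)‑5‑(1,3‑dioxolan‑2‑yl)‑3‑methylpent‑2‑enoate | O1CCOC1CC/C(C)=C/C(=O)OCC[Si](C)(C)C | intermediate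
7 | 2‑(trimethylsilyl)ethyl (2E)‑3‑methyl‑6‑oxohex‑2‑enoate | O=CCC/C(C)=C/C(=O)OCC[Si](C)(C)C | intermediate
8 | isopropenylmagnesium bromide | C=C(C)[Mg]Br | starting material
9 | 2‑(trimethylsilyl)ethyl (2E)‑6‑hydroxy‑3,7‑dimethylocta‑2,7‑dienoate, racemic at C6 | C=C(C)C(O)CC/C(C)=C/C(=O)OCC[Si](C)(C)C | intermediate
10 | ethoxyethene (ethyl vinyl ether) | C=COCC | starting material
11 | 2‑(trimethylsilyl)ethyl (2E)‑6‑(ethenyloxy)‑3,7‑dimethylocta‑2,7‑dienoate, racemic | C=COC(CC/C(C)=C/C(=O)OCC[Si](C)(C)C)C(C)=C | intermediate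
12 | 2‑(trimethylsilyl)ethyl (2E,6E)‑3,7‑dimethyl‑10‑oxodeca‑2,6‑dienoate | O=CCC/C(C)=C/CC/C(C)=C/C(=O)OCC[Si](C)(C)C | intermediate
13 | 2‑(trimethylsilyl)ethyl (2E,6E)‑10‑hydroxy‑3,7,11‑trimethyldodeca‑2,6,11‑trienoate, racemic at C10 | C=C(C)C(O)CC/C(C)=C/CC/C(C)=C/C(=O)OCC[Si](C)(C)C | intermediate
14 | 2‑(trimethylsilyl)ethyl (2E,6E)‑10‑(ethenyloxy)‑3,7,11‑trimethyldodeca‑2,6,11‑trienoate, racemic | C=COC(CC/C(C)=C/CC/C(C)=C/C(=O)OCC[Si](C)(C)C)C(C)=C | intermediate
15 | 2‑(trimethylsilyl)ethyl (2E,6E,10E)‑3,7,11‑trimethyl‑14‑oxotetradeca‑2,6,10‑trienoate | O=CCC/C(C)=C/CC/C(C)=C/CC/C(C)=C/C(=O)OCC[Si](C)(C)C | intermediate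
16 | 2‑bromoprop‑2‑en‑1‑ol | C=C(Br)CO | starting material
17 | tert‑butyl[(2‑bromoprop‑2‑en‑1‑yl)oxy]dimethylsilane | C=C(Br)CO[Si](C)(C)C(C)(C)C | intermediate
18 | 14‑O‑trimethylsilyl ether of 19 (14R) | C=C(CO[Si](C)(C)C(C)(C)C)[C@H](O[Si](C)(C)C)CC/C(C)=C/CC/C(C)=C/CC/C(C)=C/C(=O)OCC[Si](C)(C)C | intermediate
19 | 2‑(trimethylsilyl)ethyl (2E,6E,10E,14R)‑15‑({[tert‑butyl(dimethyl)silyl]oxy}methyl)‑14‑hydroxy‑3,7,11‑trimethylhexadeca‑2,6,10,15‑tetraenoate | C=C(CO[Si](C)(C)C(C)(C)C)[C@H](O)CC/C(C)=C/CC/C(C)=C/CC/C(C)=C/C(=O)OCC[Si](C)(C)C | intermediate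
20 | 2‑(trimethylsilyl)ethyl (2E)‑5‑[(1R,4aS,5S,6R,8aS)‑5‑({[tert‑butyl(dimethyl)silyl]oxy}methyl)‑6‑hydroxy‑5,8a‑dimethyl‑2‑methylidenedecahydronaphthalen‑1‑yl]‑3‑methylpent‑2‑enoate (trans‑decalin; OH and CH2OTBS equatorial, C4 methyl axial and cis to the angular methyl) | C=C1CC[C@H]2[C@@](C)(CC[C@@H](O)[C@]2(C)CO[Si](C)(C)C(C)(C)C)[C@@H]1CC/C(C)=C/C(=O)OCC[Si](C)(C)C | intermediate
21 | angelic acid, (2Z)‑2‑methylbut‑2‑enoic acid | C/C=C(/C)C(=O)O | starting material
22 | (2Z)‑2‑methylbut‑2‑enoic 2,4,6‑trichlorobenzoic anhydride | C/C=C(/C)C(=O)OC(=O)c1c(Cl)cc(Cl)cc1Cl | intermediate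
23 | 2‑(trimethylsilyl)ethyl (2E)‑5‑[(1R,4aS,5S,6R,8aS)‑5‑({[tert‑butyl(dimethyl)silyl]oxy}methyl)‑5,8a‑dimethyl‑2‑methylidene‑6‑{[(2Z)‑2‑methylbut‑2‑enoyl]oxy}decahydronaphthalen‑1‑yl]‑3‑methylpent‑2‑enoate | C=C1CC[C@H]2[C@@](C)(CC[C@@H](OC(=O)/C(C)=C\C)[C@]2(C)CO[Si](C)(C)C(C)(C)C)[C@@H]1CC/C(C)=C/C(=O)OCC[Si](C)(C)C | intermediate
24 | (2E)‑5‑[(1R,4aS,5S,6R,8aS)‑5‑(hydroxymethyl)‑5,8a‑dimethyl‑2‑methylidene‑6‑{[(2Z)‑2‑methylbut‑2‑enoyl]oxy}decahydronaphthalen‑1‑yl]‑3‑methylpent‑2‑enoic acid | C=C1CC[C@H]2[C@@](C)(CC[C@@H](OC(=O)/C(C)=C\C)[C@]2(C)CO)[C@@H]1CC/C(C)=C/C(=O)O | target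

---

**Totals**

Total step count: 11. Longest linear sequence: 10 (steps 1–6 and 8–11); step 7 is a one‑step branch.

**Three steps most likely to fail**

*Step 9.* The cobalt hydride may hand the hydrogen back before the 6‑endo closures (isomerising 19 to a ketone or silyl enol ether). It may re‑engage the exocyclic alkene of 20 and move it into the ring. The CH2OTBS/CH3 preference at C4 may be modest. The fallback sets out from 15 and comes back at 20; it makes the same C4 radical by epoxide opening and ends by an organotitanium elimination that cannot touch the product alkene. Aldehyde 15 is treated with 8 (THF, −78 °C) to give racemic 2‑(trimethylsilyl)ethyl (2E,6E,10E)‑14‑hydroxy‑3,7,11,15‑tetramethylhexadeca‑2,6,10,15‑tetraenoate F1. Sharpless kinetic‑resolution epoxidation (Ti(OiPr)4, D‑(−)‑diisopropyl tartrate, t‑BuOOH 0.55 equiv, 4 Å sieves, CH2Cl2, −20 °C) epoxidises only the 14R enantiomer, at most half of the material, to the erythro epoxy alcohol 2‑(trimethylsilyl)ethyl (2E,6E,10E,14R)‑14‑hydroxy‑3,7,11‑trimethyl‑14‑[(2S)‑2‑methyloxiran‑2‑yl]tetradeca‑2,6,10‑trienoate F2. Titanocene monochloride Cp2TiCl (trivalent titanium, from Cp2TiCl2 and Mn, THF, rt) opens the epoxide homolytically at its tertiary carbon. The C4 radical, now carrying a very bulky titanium‑bound CH2O group that sits equatorial, undergoes the same two 6‑endo closures. Trapping of the C8 radical by a second Cp2TiCl and β‑hydride elimination give the exocyclic alkene of 2‑(trimethylsilyl)ethyl (2E)‑5‑[(1R,4aS,5S,6R,8aS)‑6‑hydroxy‑5‑(hydroxymethyl)‑5,8a‑dimethyl‑2‑methylidenedecahydronaphthalen‑1‑yl]‑3‑methylpent‑2‑enoate F3. Selective silylation of its primary hydroxyl (TBSCl, imidazole, CH2Cl2, 0 °C) gives 20.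

*Step 8.* The 2‑(silyloxymethyl)vinyl bromide may couple sluggishly or with insufficient enantioselectivity. The fallback sets out from 15 and comes back at 19; it moves the stereocontrol from C–C bond formation to a ketone reduction. Compounds 15 and 17 are coupled with achiral CrCl2 (excess) and NiCl2 (cat.) in DMF to give racemic 2‑(trimethylsilyl)ethyl (2E,6E,10E)‑15‑({[tert‑butyl(dimethyl)silyl]oxy}methyl)‑14‑hydroxy‑3,7,11‑trimethylhexadeca‑2,6,10,15‑tetraenoate F4. Dess–Martin periodinane (CH2Cl2, NaHCO3) oxidises it to the enone 2‑(trimethylsilyl)ethyl (2E,6E,10E)‑15‑({[tert‑butyl(dimethyl)silyl]oxy}methyl)‑3,7,11‑trimethyl‑14‑oxohexadeca‑2,6,10,15‑tetraenoate F5. Corey–Bakshi–Shibata reduction with (S)‑2‑methyl‑oxazaborolidine and catecholborane (toluene, −78 °C), the α‑branched alkenyl group acting as the large substituent, gives the 14R alcohol 19.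

*Step 10.* The neopentyl‑type secondary alcohol may acylate slowly, and forcing conditions risk Z to E isomerisation of the angelate. The fallback sets out from 20 and comes back at 23; it builds the Z alkene on an ester that is already in place. Alcohol 20 is esterified with 2‑[bis(2,2,2‑trifluoroethoxy)phosphoryl]propanoic acid (DCC, DMAP, CH2Cl2) to give 2‑(trimethylsilyl)ethyl (2E)‑5‑[(1R,4aS,5S,6R,8aS)‑6‑({2‑[bis(2,2,2‑trifluoroethoxy)phosphoryl]propanoyl}oxy)‑5‑({[tert‑butyl(dimethyl)silyl]oxy}methyl)‑5,8a‑dimethyl‑2‑methylidenedecahydronaphthalen‑1‑yl]‑3‑methylpent‑2‑enoate F6 (mixture of epimers at the phosphonate‑bearing carbon). Still–Gennari olefination (KHMDS, 18‑crown‑6, acetaldehyde, THF, −78 °C) then gives the Z‑2‑methylbut‑2‑enoate 23.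

**Further compounds**

F1 | step 9 | 2‑(trimethylsilyl)ethyl (2E,6E,10E)‑14‑hydroxy‑3,7,11,15‑tetramethylhexadeca‑2,6,10,15‑tetraenoate (racemic) | C=C(C)C(O)CC/C(C)=C/CC/C(C)=C/CC/C(C)=C/C(=O)OCC[Si](C)(C)C
F2 | step 9 | 2‑(trimethylsilyl)ethyl (2E,6E,10E,14R)‑14‑hydroxy‑3,7,11‑trimethyl‑14‑[(2S)‑2‑methyloxiran‑2‑yl]tetradeca‑2,6,10‑trienoate | C[C@]1(CO1)[C@H](O)CC/C(C)=C/CC/C(C)=C/CC/C(C)=C/C(=O)OCC[Si](C)(C)C
F3 | step 9 | 2‑(trimethylsilyl)ethyl (2E)‑5‑[(1R,4aS,5S,6R,8aS)‑6‑hydroxy‑5‑(hydroxymethyl)‑5,8a‑dimethyl‑2‑methylidenedecahydronaphthalen‑1‑yl]‑3‑methylpent‑2‑enoate | C=C1CC[C@H]2[C@@](C)(CC[C@@H](O)[C@]2(C)CO)[C@@H]1CC/C(C)=C/C(=O)OCC[Si](C)(C)C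
F4 | step 8 | 2‑(trimethylsilyl)ethyl (2E,6E,10E)‑15‑({[tert‑butyl(dimethyl)silyl]oxy}methyl)‑14‑hydroxy‑3,7,11‑trimethylhexadeca‑2,6,10,15‑tetraenoate (racemic) | C=C(CO[Si](C)(C)C(C)(C)C)C(O)CC/C(C)=C/CC/C(C)=C/CC/C(C)=C/C(=O)OCC[Si](C)(C)C
F5 | step 8 | 2‑(trimethylsilyl)ethyl (2E,6E,10E)‑15‑({[tert‑butyl(dimethyl)silyl]oxy}methyl)‑3,7,11‑trimethyl‑14‑oxohexadeca‑2,6,10,15‑tetraenoate | C=C(CO[Si](C)(C)C(C)(C)C)C(=O)CC/C(C)=C/CC/C(C)=C/CC/C(C)=C/C(=O)OCC[Si](C)(C)C
F6 | step 10 | 2‑(trimethylsilyl)ethyl (2E)‑5‑[(1R,4aS,5S,6R,8aS)‑6‑({2‑[bis(2,2,2‑trifluoroethoxy)phosphoryl]propanoyl}oxy)‑5‑({[tert‑butyl(dimethyl)silyl]oxy}methyl)‑5,8a‑dimethyl‑2‑methylidenedecahydronaphthalen‑1‑yl]‑3‑methylpent‑2‑enoate | C=C1CC[C@H]2[C@@](C)(CC[C@@H](OC(=O)C(C)P(=O)(OCC(F)(F)F)OCC(F)(F)F)[C@]2(C)CO[Si](C)(C)C(C)(C)C)[C@@H]1CC/C(C)=C/C(=O)OCC[Si](C)(C)C
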